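## Structural features

The target is a flavonol: a 4H-chromen-4-one in which benzene ring A is fused to the 4-pyranone ring C through C4a–C8a. Ring B (4-hydroxy-3-methoxyphenyl) is attached at C2 through the C1′–C2 bond, and C3 carries a hydroxyl. Ring A is fully differentiated: hydroxyl at C5 (hydrogen-bonded to the C4 carbonyl), hydrogen at C6, a prenyl (3-methylbut-2-en-1-yl) ether at O7 and a methyl ether at O8. There is no stereocentre and no stereogenic double bond, so the problem is one of regiochemistry and chemoselectivity. The fragile element is the aryl prenyl ether. It ionises to an allyl cation under strong Brønsted or Lewis acids, is reduced or cleaved under hydrogenation, and can be ionised by electron-rich zerovalent palladium. The real difficulty is telling the oxygens apart: O7 must carry the prenyl group, O8 the methyl group, and of the two oxygens ortho to C4a only the one next to the methoxy group may become O1, because closure through the other gives the 6-methoxy isomer. The key step exploits C2: it is an sp2 carbon at the carbonyl oxidation level bonded only to C1′, C3 and O1, so it can be inserted as carbon monoxide between a ring B aryl halide carbon and the already oxygenated α-carbon (C3) of a ring A ketone, leaving O1–C2 to simple condensation.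

## Logic of the disconnections

Flavone numbering is used for all intermediates.

19 ⇒ 18. The three acetal O–CH2 bonds at O3, O5 and O4′ are cut. These hydroxyls must be masked through the strongly basic carbonylation, and one type of acetal allows a single release. Nothing is gained in skeleton, but all hydroxyl differentiation is moved to earlier compounds. The forward step must cleave three acetals without ionising the allylic C–O bond at O7, which calls for dilute protic acid at low temperature.

18 ⇒ 16. The O1–C2 bond and the C2=C3 double bond are cut (water added back). A flavone ring C is the cyclodehydration product of an ortho-hydroxyaryl 1,3-diketone, so ring C opens to an acyclic chain. The forward step must close only through the C8a oxygen. O5 therefore has to stay blocked until dehydration is complete, so ring closure and acetal removal are kept as separate operations.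

16 ⇒ 12 + 14 + 15. The C1′–C2 and C2–C3 bonds are cut. C2 lies between an aryl carbon and an enolisable carbon and has the oxidation level of carbon monoxide. The cut is convergent, gives two fragments of similar size and keeps the C3 oxygen in place from the start. The forward step demands a single carbon monoxide insertion, acylation at carbon (or convergence of the O-acylated material), and tolerance of a free phenol and of the prenyl ether.

14 ⇒ 13. The acetal O–CH2 bond at O4′ is cut. The free phenol would consume base and acylpalladium, so it is masked with the same acetal as the other hydroxyls.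

12 ⇒ 11 ⇒ 10. The ketone is taken back to the carbinol, and then the C4–C3 bond is cut. This leads to an aldehyde and a lithiated, acetal-protected hydroxymethyl unit, so C3 arrives with its oxygen in one C–C bond formation. The addition must tolerate a phenoxide, and the oxidation must spare the phenol and the alkene.

10 ⇒ 8 + 9. The O7–CH2 bond is cut. In 8 the two hydroxyls differ: one is chelated to the aldehyde, the other is a free vinylogous acid. The forward step must alkylate only the latter, at oxygen and at the primary carbon of 9.

8 ⇒ 6. The C4a–C4 (aryl–formyl) bond is cut. The two open ring positions of 6 are equivalent by symmetry, so only one aldehyde can form, and the formylation is the symmetry-breaking event. The forward step must stop at mono-formylation and leave the acetal intact.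

6 ⇒ 5 ⇒ 4. The two O–Si bonds and then the acetal O–CH2 bond at O5 are cut. The acetal must sit only on the oxygen para to the methoxy group, which requires the two flanking oxygens to be masked by an orthogonal, fluoride-labile group at that moment.

4 ⇒ 2. The aryl C5–O bond is cut (through a C–B bond). C5 is meta to both ring oxygens and out of reach of electrophilic substitution, but it is the only C–H of 2 without an ortho substituent. The forward step relies on steric control.

2 ⇒ 1. The two O–Si bonds are cut, which leads to the commercial symmetric diol. The silyl groups remove the acidic protons and supply the steric bias for the C–H functionalisation.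

## Other disconnections considered

Alternative 1: The cut runs through ring A itself, at C4a–C5 and C8–C8a. In the forward sense the electron-rich diene A1 would add to the bromoalkynoate A2 in a Diels–Alder reaction, and the adduct would aromatise by loss of methanol to the benzoate A3. In A3 the ester carbon is C4, the bromine marks C8a and the 3-methoxy group is the future C8 substituent.
- In its favour: the substitution pattern follows from the polarity of the two partners (the nucleophilic, methoxy-bearing diene terminus bonds to the bromine-bearing alkyne carbon). No symmetric intermediate has to be desymmetrised and no C–H functionalisation is needed. On regiochemical certainty of ring A this is equal to, and arguably better than, the borylation of 2, and it avoids handling 15.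
- Against it here: A1 and A2 are sensitive compounds that must be prepared. A3 contains only ring A and C4, so C3, C2, ring B and O1 are all still missing. The two hydroxyls of A3 need the same differentiation as those of 8 (equal on that point). O1–C8a would have to be made by metal-catalysed C–O coupling at a bromide flanked by two substituents, where the chosen plan uses the spontaneous addition of a free phenol.
- Comparison: the cycloaddition is mechanistically reliable, but it spends the key step on a tetra-oxygenated benzene that the chosen plan derives from a commercial arene in two operations. The number of steps after A3 would be expected to exceed that after 6.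

Alternative 2: The cut is at C4–C4a and O1–C2, so ring C forms in one thermal operation. The symmetric resorcinol A4 and the α-benzyloxy β-ketoester A5 would be heated neat to about 240 °C to give the flavone A6 by C-acylation and condensation.
- In its favour: the step is highly convergent and closes ring C with the C3 oxygen already in place. The symmetry of A4 makes the regiochemistry unambiguous. A6 has the 7-hydroxyl as its only free hydroxyl, ready for alkylation with 9. On step count, and on addressing O7 selectively, this alternative is better than the chosen plan, and it needs neither palladium nor 15.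
- Against it here: the temperature is compatible only with robust protecting groups such as benzyl, and benzyl ethers cannot be removed once the prenyl ether is present. Hydrogenolysis would saturate or cleave the allylic ether, and Lewis acids strong enough for debenzylation would strip the prenyl group and threaten the methyl ethers. Acetals that would suit the end-game would not be expected to survive a phenolic melt. The α-alkoxy β-ketoester A5 is also prone to thermal decarboxylative decomposition.
- Comparison: the thermal demand of the mechanism conflicts with the acid- and reduction-sensitive prenyl ether. The chosen plan stays at or below 90 °C and ends with acetals that leave under dilute acid. The alternative wins on brevity and loses on the deprotection.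

Alternative 3: The cut is at C4a–C4 and C4–C3, with 15 as C4, followed by O1–C2. A palladium–phosphine catalyst in a secondary amine would couple the iodoresorcinol A7, 15 and the arylacetylene A8 to the alkynyl ketone A10, whose ortho hydroxyl would add to the triple bond to give the flavone A9.
- In its favour: it is the same family of three-component carbonylation, so it is equal to the chosen plan in catalyst type and in the handling of 15. A7 would come from 6 by a single iodination, so the ring A partner needs about four steps fewer than 12. Ring C closes in the key step itself, and the 7-hydroxyl of A9 is free for direct alkylation with 9. On all three points it is better.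
- Against it here: C3 arrives as C–H. The 3-hydroxyl would have to be introduced afterwards, by epoxidation of the C2=C3 bond or by C3 metalation and oxidation. An electrophilic oxidant would attack the more electron-rich prenyl alkene first, so the oxidation would have to precede the alkylation and be carried out with a free 7-hydroxyl. A10 can also close in the 5-exo mode to an aurone, and the two free phenols of A7 can be aroylated by the acylpalladium intermediate.
- Comparison: the alternative is shorter to the flavone core but ends one oxidation level too low at C3. The chosen plan brings that oxygen in as the α-alkoxy group of 12 and needs no late oxidation in the presence of the prenyl group.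

Key step: step 10

Remark on the chemistry: 16 is drawn as the open diketone. It is expected to equilibrate with its enol and with hemiketal 17, and its C3 centre is configurationally labile, so no compound of the route needs a stereodescriptor. Abbreviations: TBS = tert-butyldimethylsilyl, MOM = methoxymethyl, prenyl = 3-methylbut-2-en-1-yl.

## Steps

Step 1
Reactants: 1 2-methoxyresorcinol (2-methoxybenzene-1,3-diol)
Product: 2 1,3-bis(tert-butyldimethylsilyloxy)-2-methoxybenzene
Conditions: TBSCl (2.4 equiv), imidazole, DMF, rt
Reagents that add atoms: tert-butyldimethylsilyl chloride, CC(C)(C)[Si](C)(C)Cl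
Why: Imidazole-promoted silylation of both phenols removes the acidic O–H bonds before the iridium chemistry, and the two bulky silyloxy groups shield C4 and C6 so that C5 is the only unhindered C–H position.

Step 2
Reactants: 2 1,3-bis(tert-butyldimethylsilyloxy)-2-methoxybenzene
Product: 4 3,5-bis(tert-butyldimethylsilyloxy)-4-methoxyphenol, via aryl pinacol boronate 3 (not isolated)
Conditions: [Ir(OMe)(cod)]2 (1.5 mol %), 4,4′-di-tert-butyl-2,2′-bipyridine (3 mol %), B2pin2 (1.0 equiv), THF, 80 °C; then Oxone (2KHSO5·KHSO4·K2SO4), acetone/H2O, rt, 10 min; NaHSO3 quench
Reagents that add atoms: potassium peroxymonosulfate (active salt of Oxone), [K+].[O-]S(=O)(=O)OO (the phenol oxygen); bis(pinacolato)diboron, CC1(C)OB(OC1(C)C)B1OC(C)(C)C(C)(C)O1 (boron of intermediate 3 only)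
Why: Iridium-catalysed C–H borylation (Hartwig–Miyaura type) is sterically controlled and should select C5, the only C–H without an ortho substituent. Ipso-oxidation of the C–B bond of 3 by peroxymonosulfate (1,2-aryl shift from boron to oxygen) then gives the phenol at the same carbon, and the aryl silyl ethers tolerate the short, mildly acidic oxidation.

Step 3
Reactants: 4 3,5-bis(tert-butyldimethylsilyloxy)-4-methoxyphenol
Product: 5 1,3-bis(tert-butyldimethylsilyloxy)-2-methoxy-5-(methoxymethoxy)benzene
Conditions: MOMCl (1.5 equiv), iPr2NEt, CH2Cl2, 0 °C → rt
Reagents that add atoms: chloromethyl methyl ether, COCCl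
Why: Base-mediated O-alkylation (Williamson type) of the only free phenol places the acetal on the oxygen that becomes O5 of the flavone; no selectivity question arises because the other two oxygens are silylated.

Step 4
Reactants: 5 1,3-bis(tert-butyldimethylsilyloxy)-2-methoxy-5-(methoxymethoxy)benzene
Product: 6 2-methoxy-5-(methoxymethoxy)benzene-1,3-diol
Conditions: Bu4NF (2.2 equiv), THF, 0 °C, under N2; aq. NH4Cl
Reagents that add atoms: none
Why: Fluoride-induced cleavage of both aryl silyl ethers (driven by the Si–F bond) is orthogonal to the acetal and to the methyl ether and returns a mirror-symmetric diol whose two hydroxyls are still equivalent.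

Step 5
Reactants: 6 2-methoxy-5-(methoxymethoxy)benzene-1,3-diol
Product: 8 2,4-dihydroxy-3-methoxy-6-(methoxymethoxy)benzaldehyde, via benzylic alcohol 7 (not isolated)
Conditions: MgCl2 (3 equiv), Et3N (6 equiv), (CH2O)n (2.5 equiv CH2O), THF, 65 °C; aq. NH4Cl
Reagents that add atoms: formaldehyde (as paraformaldehyde), C=O
Why: In the magnesium-mediated ortho-formylation (Casnati–Skattebøl reaction) the magnesium phenoxide delivers formaldehyde to the ortho carbon, and the benzylic alkoxide 7 is oxidised by a second formaldehyde through Oppenauer-type hydride transfer. The two open ring positions are equivalent, so only one aldehyde can form, and the step breaks the symmetry: the 2-hydroxyl becomes chelated to the carbonyl while the 4-hydroxyl stays free.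

Step 6
Reactants: 8 2,4-dihydroxy-3-methoxy-6-(methoxymethoxy)benzaldehyde; 9 prenyl bromide (1-bromo-3-methylbut-2-ene)
Product: 10 2-hydroxy-3-methoxy-6-(methoxymethoxy)-4-(prenyloxy)benzaldehyde
Conditions: K2CO3 (1.2 equiv), 9 (1.1 equiv), acetone, rt → 40 °C
Reagents that add atoms: none
Why: Williamson etherification under weak base ionises and alkylates the para hydroxyl (a non-chelated vinylogous acid), while the ortho hydroxyl stays locked in its hydrogen bond to the aldehyde. O-alkylation by SN2 attack at the primary carbon of 9 is expected in acetone.

Step 7
Reactants: 10 2-hydroxy-3-methoxy-6-(methoxymethoxy)-4-(prenyloxy)benzaldehyde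
Product: 11 racemic 2-[1-hydroxy-2-(methoxymethoxy)ethyl]-6-methoxy-3-(methoxymethoxy)-5-(prenyloxy)phenol
Conditions: 10, NaH (1.05 equiv), THF, 0 °C; added to Bu3SnCH2OCH2OCH3 (1.4 equiv)/n-BuLi (1.35 equiv), THF, −78 °C; −78 → −40 °C; aq. NH4Cl
Reagents that add atoms: tributyl[(methoxymethoxy)methyl]stannane, CCCC[Sn](CCCC)(CCCC)COCOC
Why: Tin–lithium exchange generates the α-alkoxymethyllithium, which adds 1,2 to the aldehyde of the pre-formed sodium phenoxide, so no organolithium is spent on the acidic proton. The new carbinol centre is formed without control (racemic) and is removed in step 8.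

Step 8
Reactants: 11 racemic 2-[1-hydroxy-2-(methoxymethoxy)ethyl]-6-methoxy-3-(methoxymethoxy)-5-(prenyloxy)phenol
Product: 12 1-[2-hydroxy-3-methoxy-6-(methoxymethoxy)-4-(prenyloxy)phenyl]-2-(methoxymethoxy)ethan-1-one
Conditions: activated MnO2 (15 equiv), CH2Cl2, rt
Reagents that add atoms: none
Why: MnO2 oxidises the benzylic secondary alcohol to the aryl ketone under neutral heterogeneous conditions that should leave the prenyl alkene, the acetals and the phenol untouched; the product is stabilised by the hydrogen bond between the 2-hydroxyl and the new carbonyl.

Step 9
Reactants: 13 4-bromo-2-methoxyphenol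
Product: 14 4-bromo-2-methoxy-1-(methoxymethoxy)benzene
Conditions: MOMCl (1.3 equiv), iPr2NEt, CH2Cl2, 0 °C → rt
Reagents that add atoms: chloromethyl methyl ether, COCCl
Why: Base-mediated O-alkylation of the phenol removes the acidic ring B proton, which would otherwise consume base and acylpalladium in step 10, and uses the same acetal as the other masked hydroxyls so that one final operation releases all of them.

Step 10
Reactants: 12 1-[2-hydroxy-3-methoxy-6-(methoxymethoxy)-4-(prenyloxy)phenyl]-2-(methoxymethoxy)ethan-1-one; 14 4-bromo-2-methoxy-1-(methoxymethoxy)benzene; 15 carbon monoxide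
Product: 16 racemic 1-[2-hydroxy-3-methoxy-6-(methoxymethoxy)-4-(prenyloxy)phenyl]-2-(methoxymethoxy)-3-[3-methoxy-4-(methoxymethoxy)phenyl]propane-1,3-dione
Conditions: Pd(dba)2 (5 mol %), Xantphos (6 mol %), NaN(SiMe3)2 (3.3 equiv), 14 (1.2 equiv), CO (1 atm, sealed two-chamber vessel), 1,4-dioxane/THF, 80 °C; aq. NH4Cl
Reagents that add atoms: none
Why: Xantphos-ligated zerovalent palladium adds oxidatively to the C–Br bond of 14, carbon monoxide inserts to give an aroyl complex of divalent palladium, the sodium enolate of 12 (formed together with the phenoxide by the silylamide) displaces bromide, and C–C reductive elimination forms C2–C3 while the inserted carbonyl becomes C2 bonded to C1′. The closest known reaction type is the palladium-catalysed carbonylative α-arylation of aryl ketones with aryl halides to 1,3-diketones, including 2-hydroxyacetophenones as flavone precursors; the α-alkoxy group is a substrate variation. No ring is closed in this step. The new C3 stereocentre is not controlled by any element: it lies between two carbonyls, is configurationally labile and becomes sp2 in step 11, so 16 is racemic. A single carbon monoxide insertion in preference to direct α-arylation is secured by the wide bite angle of the diphosphine and the carbon monoxide atmosphere. Any aroyl group that lands on the phenoxide oxygen is moved to carbon by the excess base through Baker–Venkataraman acyl transfer, and the third equivalent of base converts the product into its unreactive diketonate, which stops a second acylation. The prenyl ether should survive because the aryloxide of the doubly deprotonated ring A is a poor leaving group and the trisubstituted alkene binds carbon-monoxide-saturated zerovalent palladium weakly, so allylic ionisation is not expected.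

Step 11
Reactants: 16 racemic 1-[2-hydroxy-3-methoxy-6-(methoxymethoxy)-4-(prenyloxy)phenyl]-2-(methoxymethoxy)-3-[3-methoxy-4-(methoxymethoxy)phenyl]propane-1,3-dione
Product: 18 8-methoxy-2-[3-methoxy-4-(methoxymethoxy)phenyl]-3,5-bis(methoxymethoxy)-7-(prenyloxy)-4H-chromen-4-one, via cyclic hemiketal 17 (not isolated)
Conditions: NaOAc (3 equiv), AcOH, 90 °C
Reagents that add atoms: none
Why: In this buffered cyclodehydration the free C8a hydroxyl adds to the C2 ketone (6-exo-trig) to give hemiketal 17, which loses water through an oxocarbenium ion stabilised by O1 and ring B to give the 4-pyranone. Acetate-buffered acetic acid is too weak to cleave the aryl acetals or ionise the prenyl ether at a competitive rate, so O5 stays blocked until closure through the C8a oxygen is irreversible, which fixes the 8-methoxy regiochemistry.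

Step 12
Reactants: 18 8-methoxy-2-[3-methoxy-4-(methoxymethoxy)phenyl]-3,5-bis(methoxymethoxy)-7-(prenyloxy)-4H-chromen-4-one
Product: 19 3,5-dihydroxy-2-(4-hydroxy-3-methoxyphenyl)-8-methoxy-7-(prenyloxy)-4H-chromen-4-one (target)
Conditions: HCl (about 0.5 M) in MeOH/THF, 0 °C → rt, monitored; NaHCO3 quench
Reagents that add atoms: none
Why: Acid-catalysed transacetalisation to methanol removes the three methoxymethyl groups through the methoxymethyl oxocarbenium ion, which forms far more readily than the dimethylallyl cation needed to cleave the prenyl ether, so dilute acid at or below room temperature should be selective. The acetals at O5 and O3 are further activated by the neighbouring C4 carbonyl.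

## Compound list

1 | 2-methoxyresorcinol (2-methoxybenzene-1,3-diol) | COc1c(O)cccc1O | starting material
2 | 1,3-bis(tert-butyldimethylsilyloxy)-2-methoxybenzene | COc1c(O[Si](C)(C)C(C)(C)C)cccc1O[Si](C)(C)C(C)(C)C | intermediate
3 | 2-[3,5-bis(tert-butyldimethylsilyloxy)-4-methoxyphenyl]-4,4,5,5-tetramethyl-1,3,2-dioxaborolane | COc1c(O[Si](C)(C)C(C)(C)C)cc(B2OC(C)(C)C(C)(C)O2)cc1O[Si](C)(C)C(C)(C)C | intermediate (not isolated)
4 | 3,5-bis(tert-butyldimethylsilyloxy)-4-methoxyphenol | COc1c(O[Si](C)(C)C(C)(C)C)cc(O)cc1O[Si](C)(C)C(C)(C)C | intermediate
5 | 1,3-bis(tert-butyldimethylsilyloxy)-2-methoxy-5-(methoxymethoxy)benzene | COCOc1cc(O[Si](C)(C)C(C)(C)C)c(OC)c(O[Si](C)(C)C(C)(C)C)c1 | intermediate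
6 | 2-methoxy-5-(methoxymethoxy)benzene-1,3-diol | COCOc1cc(O)c(OC)c(O)c1 | intermediate
7 | 4-(hydroxymethyl)-2-methoxy-5-(methoxymethoxy)benzene-1,3-diol (as its magnesium salt) | COCOc1cc(O)c(OC)c(O)c1CO | intermediate (not isolated)
8 | 2,4-dihydroxy-3-methoxy-6-(methoxymethoxy)benzaldehyde | COCOc1cc(O)c(OC)c(O)c1C=O | intermediate
9 | prenyl bromide (1-bromo-3-methylbut-2-ene) | CC(C)=CCBr | starting material
10 | 2-hydroxy-3-methoxy-6-(methoxymethoxy)-4-[(3-methylbut-2-en-1-yl)oxy]benzaldehyde | COCOc1cc(OCC=C(C)C)c(OC)c(O)c1C=O | intermediate
11 | racemic 2-[1-hydroxy-2-(methoxymethoxy)ethyl]-6-methoxy-3-(methoxymethoxy)-5-[(3-methylbut-2-en-1-yl)oxy]phenol | COCOCC(O)c1c(O)c(OC)c(OCC=C(C)C)cc1OCOC | intermediate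
12 | 1-{2-hydroxy-3-methoxy-6-(methoxymethoxy)-4-[(3-methylbut-2-en-1-yl)oxy]phenyl}-2-(methoxymethoxy)ethan-1-one | COCOCC(=O)c1c(O)c(OC)c(OCC=C(C)C)cc1OCOC | intermediate
13 | 4-bromo-2-methoxyphenol | COc1cc(Br)ccc1O | starting material
14 | 4-bromo-2-methoxy-1-(methoxymethoxy)benzene | COCOc1ccc(Br)cc1OC | intermediate
15 | carbon monoxide | [C-]#[O+] | starting material
16 | racemic 1-{2-hydroxy-3-methoxy-6-(methoxymethoxy)-4-[(3-methylbut-2-en-1-yl)oxy]phenyl}-2-(methoxymethoxy)-3-[3-methoxy-4-(methoxymethoxy)phenyl]propane-1,3-dione | COCOC(C(=O)c1ccc(OCOC)c(OC)c1)C(=O)c1c(O)c(OC)c(OCC=C(C)C)cc1OCOC | intermediate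
17 | 2-hydroxy-8-methoxy-2-[3-methoxy-4-(methoxymethoxy)phenyl]-3,5-bis(methoxymethoxy)-7-[(3-methylbut-2-en-1-yl)oxy]-2,3-dihydro-4H-chromen-4-one (racemic, mixture of diastereomers) | COCOC1C(=O)c2c(OCOC)cc(OCC=C(C)C)c(OC)c2OC1(O)c1ccc(OCOC)c(OC)c1 | intermediate (not isolated)
18 | 8-methoxy-2-[3-methoxy-4-(methoxymethoxy)phenyl]-3,5-bis(methoxymethoxy)-7-[(3-methylbut-2-en-1-yl)oxy]-4H-chromen-4-one | COCOc1ccc(-c2oc3c(OC)c(OCC=C(C)C)cc(OCOC)c3c(=O)c2OCOC)cc1OC | intermediate
19 | 3,5-dihydroxy-2-(4-hydroxy-3-methoxyphenyl)-8-methoxy-7-[(3-methylbut-2-en-1-yl)oxy]-4H-chromen-4-one (achiral) | COc1cc(-c2oc3c(OC)c(OCC=C(C)C)cc(O)c3c(=O)c2O)ccc1O | target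

## Step count and least certain steps

Total: 12 steps. Longest linear sequence: 11 steps (steps 1–8, 10, 11, 12); step 9 is the one-step ring B branch.

**Step 10 (key step).** The most likely failures are these:
- aroylation of the phenoxide oxygen without the following acyl transfer to carbon;
- capture of the aroylpalladium species by the silylamide (aminocarbonylation);
- slow oxidative addition of the electron-rich bromide, leaving time for direct α-arylation without carbon monoxide insertion or for ionisation of the allylic ether by zerovalent palladium.

The fallback sets out from 12 and 14 and rejoins the route at 16. Bromine–lithium exchange on 14 (n-BuLi, THF, −78 °C) and carboxylation with CO2 would give 3-methoxy-4-(methoxymethoxy)benzoic acid F1. Carbodiimide esterification of the phenol of 12 (EDC·HCl, DMAP, CH2Cl2) would give 2-methoxy-5-(methoxymethoxy)-6-[(methoxymethoxy)acetyl]-3-(prenyloxy)phenyl 3-methoxy-4-(methoxymethoxy)benzoate F2. Baker–Venkataraman rearrangement (LiN(SiMe3)2, THF, −20 °C → rt) would then move the aroyl group from oxygen to the α-carbon and give 16 without palladium or carbon monoxide.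

**Step 12.** The likely failure is acid-induced ionisation of the allylic C–O bond at O7 (loss of the prenyl group, or its migration to C6) competing with methanolysis of the least reactive acetal at O4′. The fallback sets out from 18 and rejoins at 19, installing the prenyl group after all acid chemistry:
- Forcing acidolysis of 18 (HCl, MeOH, 60 °C; methanol captures the allyl cation) would give 3,5,7-trihydroxy-2-(4-hydroxy-3-methoxyphenyl)-8-methoxy-4H-chromen-4-one F3.
- Peracetylation (Ac2O, pyridine) would give the tetraacetate F4.
- Treatment with 9 and K2CO3 in refluxing acetone would exchange the most electrophilic ester, the 7-acetate, for the prenyl ether and give the 3,5,4′-triacetate F5. This is the known selective 7-O-alkylation of flavonol peracetates.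
- Mild deacetylation (K2CO3, MeOH, 0 °C) would give 19.

**Step 8.** The likely failure is oxidation of the electron-rich free phenol ring (quinone or quinone methide formation) or sluggish oxidation of the hindered α-alkoxy carbinol. The fallback sets out from 10 and rejoins at 12 without any alcohol oxidation:
- Pinnick oxidation (NaClO2, NaH2PO4, 2-methyl-2-butene, t-BuOH/H2O) would give 2-hydroxy-3-methoxy-6-(methoxymethoxy)-4-(prenyloxy)benzoic acid F6.
- Coupling with N,O-dimethylhydroxylamine hydrochloride (EDC·HCl, iPr2NEt) would give the Weinreb amide 2-hydroxy-N,3-dimethoxy-6-(methoxymethoxy)-N-methyl-4-(prenyloxy)benzamide F7.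
- Deprotonation with NaH and addition of the lithium reagent of step 7 would give 12 directly through the chelated tetrahedral intermediate.

**Step 5.** The likely failure is a second formylation at the remaining activated ring position, or loss of the acetal by chelation to magnesium on heating. The fallback sets out from 4 and rejoins at 10, formylating before any acetal is present:
- Desilylation of 4 (Bu4NF, THF) would give 2-methoxybenzene-1,3,5-triol F8.
- Vilsmeier–Haack formylation (POCl3, DMF; aqueous hydrolysis) would give 2,4,6-trihydroxy-3-methoxybenzaldehyde F9.
- Alkylation of the para hydroxyl with 9 (K2CO3, acetone) would give 2,6-dihydroxy-3-methoxy-4-(prenyloxy)benzaldehyde F10.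
- One equivalent of MOMCl/iPr2NEt would be expected to acetalise the less hindered ortho hydroxyl (the one remote from the methoxy group) and give 10.

The selectivity of this last acetalisation is the fallback's own weak point.

## Further compounds

F1 | step 10 | 3-methoxy-4-(methoxymethoxy)benzoic acid | COCOc1ccc(C(=O)O)cc1OC
F2 | step 10 | 2-methoxy-5-(methoxymethoxy)-6-[(methoxymethoxy)acetyl]-3-[(3-methylbut-2-en-1-yl)oxy]phenyl 3-methoxy-4-(methoxymethoxy)benzoate | COCOCC(=O)c1c(OC(=O)c2ccc(OCOC)c(OC)c2)c(OC)c(OCC=C(C)C)cc1OCOC
F3 | step 12 | 3,5,7-trihydroxy-2-(4-hydroxy-3-methoxyphenyl)-8-methoxy-4H-chromen-4-one | COc1cc(-c2oc3c(OC)c(O)cc(O)c3c(=O)c2O)ccc1O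
F4 | step 12 | 2-[4-(acetyloxy)-3-methoxyphenyl]-8-methoxy-4-oxo-4H-chromene-3,5,7-triyl triacetate | COc1cc(-c2oc3c(OC)c(OC(C)=O)cc(OC(C)=O)c3c(=O)c2OC(C)=O)ccc1OC(C)=O
F5 | step 12 | 2-[4-(acetyloxy)-3-methoxyphenyl]-8-methoxy-7-[(3-methylbut-2-en-1-yl)oxy]-4-oxo-4H-chromene-3,5-diyl diacetate | COc1cc(-c2oc3c(OC)c(OCC=C(C)C)cc(OC(C)=O)c3c(=O)c2OC(C)=O)ccc1OC(C)=O
F6 | step 8 | 2-hydroxy-3-methoxy-6-(methoxymethoxy)-4-[(3-methylbut-2-en-1-yl)oxy]benzoic acid | COCOc1cc(OCC=C(C)C)c(OC)c(O)c1C(=O)O
F7 | step 8 | 2-hydroxy-N,3-dimethoxy-6-(methoxymethoxy)-N-methyl-4-[(3-methylbut-2-en-1-yl)oxy]benzamide | COCOc1cc(OCC=C(C)C)c(OC)c(O)c1C(=O)N(C)OC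
F8 | step 5 | 2-methoxybenzene-1,3,5-triol | COc1c(O)cc(O)cc1O
F9 | step 5 | 2,4,6-trihydroxy-3-methoxybenzaldehyde | COc1c(O)cc(O)c(C=O)c1O
F10 | step 5 | 2,6-dihydroxy-3-methoxy-4-[(3-methylbut-2-en-1-yl)oxy]benzaldehyde | COc1c(OCC=C(C)C)cc(O)c(C=O)c1O
A1 | alternative 1 | 1,4-dimethoxy-1,3-bis(trimethylsilyloxy)buta-1,3-diene (double-bond geometry left open) | COC=C(O[Si](C)(C)C)C=C(OC)O[Si](C)(C)C
A2 | alternative 1 | methyl 3-bromopropiolate | COC(=O)C#CBr
A3 | alternative 1 | methyl 2-bromo-4,6-dihydroxy-3-methoxybenzoate | COC(=O)c1c(O)cc(O)c(OC)c1Br
A4 | alternative 2 | 5-(benzyloxy)-2-methoxybenzene-1,3-diol | COc1c(O)cc(OCc2ccccc2)cc1O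
A5 | alternative 2 | racemic ethyl 2-(benzyloxy)-3-[4-(benzyloxy)-3-methoxyphenyl]-3-oxopropanoate | CCOC(=O)C(OCc1ccccc1)C(=O)c1ccc(OCc2ccccc2)c(OC)c1
A6 | alternative 2 | 3,5-bis(benzyloxy)-2-[4-(benzyloxy)-3-methoxyphenyl]-7-hydroxy-8-methoxy-4H-chromen-4-one | COc1cc(-c2oc3c(OC)c(O)cc(OCc4ccccc4)c3c(=O)c2OCc2ccccc2)ccc1OCc1ccccc1
A7 | alternative 3 | 4-iodo-2-methoxy-5-(methoxymethoxy)benzene-1,3-diol | COCOc1cc(O)c(OC)c(O)c1I
A8 | alternative 3 | 4-ethynyl-2-methoxy-1-(methoxymethoxy)benzene | COCOc1ccc(C#C)cc1OC
A9 | alternative 3 | 7-hydroxy-8-methoxy-5-(methoxymethoxy)-2-[3-methoxy-4-(methoxymethoxy)phenyl]-4H-chromen-4-one | COCOc1ccc(-c2cc(=O)c3c(OCOC)cc(O)c(OC)c3o2)cc1OC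
A10 | alternative 3 | 1-[2,4-dihydroxy-3-methoxy-6-(methoxymethoxy)phenyl]-3-[3-methoxy-4-(methoxymethoxy)phenyl]prop-2-yn-1-one | COCOc1ccc(C#CC(=O)c2c(OCOC)cc(O)c(OC)c2O)cc1OC
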